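**Plan**
Retrosynthesis (ring atoms: C2 = quaternary carbon, C1 = the C=O between C2 and the prenyl-bearing sp2 carbon C3, C4 = C–OH, C5 = benzoyl-bearing carbon, C6 = second C=O): the C2–CH2(geranyl) bond is cut first, which uncovers a symmetric diprenyl acylphloroglucinol; then the ring bonds C1–C2 and C3–C4 are cut together, leaving a C2–C6–C5–C4 unit (a benzoyl-bearing β-keto ester) and an O=C1–C3 unit (a C7 ester).
Enabling feature: the six-membered ring is an enolised cyclohexane-1,3,5-trione in which carbonyl-level carbons (C1, C4, C6) alternate with α-carbons (C2, C3, C5). C1–C2 and C3–C4 are therefore both Claisen bonds, the C1–C3 unit is a plain ester with its α-CH2, and aromatisation to the phloroglucinol tautomer drives a one-flask [4+2] double Claisen.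
Forward: γ-prenylation of ethyl acetoacetate and C-benzoylation give the four-carbon unit; a Johnson–Claisen rearrangement gives the two-carbon unit; the double Claisen closes the only ring with both prenyl groups placed regiospecifically; geranylation completes the skeleton.
Stereochemistry: the single stereocentre (C2, R) is created in the last step by a ligand-controlled Pd-catalysed allylic alkylation that desymmetrises the phloroglucinol (its two prenyl-bearing carbons have enantiotopic faces); the E-olefin of the geranyl group comes from geraniol.

Key step: step 4

Assumption: the sense of induction of the chiral ligand in step 6 cannot be predicted with certainty for this nucleophile; the ligand is defined as the enantiomer for which a test run shows the (R) product.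

Step 1
Reactants: 1 ethyl acetoacetate; 2 prenyl bromide (1-bromo-3-methylbut-2-ene)
Product: 3 ethyl 7-methyl-3-oxooct-6-enoate
Conditions: NaH (1.1 equiv), THF, 0 °C; n-BuLi (1.05 equiv), 0 °C; 2 (1.0 equiv), 0 °C → rt; 1 M HCl
Reagents that add atoms: none
Why: γ-Alkylation of the acetoacetate dianion: the more basic terminal carbanion is alkylated by SN2 at the primary allylic carbon, so the prenyl unit is attached linearly at C4 and the α-position stays free; no stereocentre is formed.

Step 2
Reactants: 3 ethyl 7-methyl-3-oxooct-6-enoate; 4 benzoyl chloride
Product: 5 ethyl 2-benzoyl-7-methyl-3-oxooct-6-enoate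
Conditions: MgCl2 (1.0 equiv), pyridine (2.0 equiv), CH2Cl2, 0 °C; 4 (1.05 equiv), 0 °C → rt; 1 M HCl
Reagents that add atoms: none
Why: Magnesium-mediated C-acylation of a β-keto ester: the chelated magnesium enolate is acylated at carbon and the more acidic triacylmethane product is held as its magnesium chelate, which suppresses O-acylation and a second acylation; no configurationally stable stereocentre is formed.

Step 3
Reactants: 6 2-methylbut-3-en-2-ol; 7 triethyl orthoacetate
Product: 10 ethyl 5-methylhex-4-enoate, via mixed orthoester 8 (not isolated), via ketene acetal 9 (not isolated)
Conditions: 7 (5 equiv), EtCO2H (5 mol %), 140 °C, EtOH distilled off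
Reagents that add atoms: none
Why: Johnson–Claisen rearrangement: acid-catalysed exchange gives the mixed orthoester, loss of ethanol gives the ketene acetal, and the [3,3]-shift through a chair transition state transfers the chain to the vinyl terminus and creates the dimethyl-substituted (stereochemically unambiguous) olefin; no stereocentre is formed.

Step 4
Reactants: 5 ethyl 2-benzoyl-7-methyl-3-oxooct-6-enoate; 10 ethyl 5-methylhex-4-enoate
Product: 12 clusiaphenone B (2,4,6-trihydroxy-3,5-diprenylbenzophenone), via open-chain tetracarbonyl ester 11 (not isolated)
Conditions: LDA (commercial solution, 3.3 equiv), THF, −78 → 0 °C; 10 (1.2 equiv), 0 °C → rt; LDA (1.1 equiv), 0 → 50 °C; 1 M HCl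
Reagents that add atoms: none
Why: LDA converts 5 into its dianion (the triacylmethanide plus the carbanion at the CH2 next to the aliphatic ketone); this terminal carbanion is acylated by ester 10 to give 11 as its polyanion (bond C2–C1), and the CH2 of the newly attached acyl unit then attacks the ethyl ester of the same chain (bond C3–C4) with loss of ethoxide, after which the trione tautomerises to the phloroglucinol. The closest known reaction types are the terminal C-acylation of 1,3-dicarbonyl dianions with esters and the base-mediated double Claisen (Dieckmann-type) synthesis of cyclohexane-1,3,5-triones from ketones and malonates, i.e. a polyketide-type Claisen aromatisation. The single carbocycle closes in the 6-(enolendo)-exo-trig mode on the ester carbonyl. No stereocentre is formed, since 12 is planar and symmetric and the two epimerisable centres of 11 vanish on aromatisation. The step needs C-acylation of the terminal carbanion and Claisen closure onto the ester instead of aldol closure onto the benzoyl carbonyl or lactonisation to a 4-hydroxy-2-pyranone. This should be secured because the terminal carbanion is the only strongly nucleophilic site of the polyanion, only the ester carries a leaving group, aldol addition is reversible, and formation of the aromatic phenoxide is not.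

Step 5
Reactants: 13 geraniol; 14 methyl chloroformate
Product: 15 geranyl methyl carbonate [(2E)-3,7-dimethylocta-2,6-dienyl methyl carbonate]
Conditions: pyridine (1.5 equiv), CH2Cl2, 0 °C
Reagents that add atoms: none
Why: O-Acylation of a primary allylic alcohol with a chloroformate (carbonate formation) leaves the E-olefin untouched; no stereocentre is formed.

Step 6
Reactants: 12 clusiaphenone B; 15 geranyl methyl carbonate
Product: 16 kolanone, (R)-configured at the quaternary ring carbon
Conditions: Pd2(dba)3·CHCl3 (2.5 mol %), trans-N,N′-bis[2-(diphenylphosphino)benzoyl]cyclohexane-1,2-diamine (7.5 mol %; the enantiomer that delivers the R configuration of 16), 15 (1.05 equiv), degassed THF, 0 °C → rt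
Reagents that add atoms: none
Why: Pd-catalysed asymmetric allylic alkylation (Tsuji–Trost) with dearomatisation: ionisation of 15 gives the syn-π-geranyl–Pd(ligand) cation and, after loss of CO2, methoxide, which deprotonates 12; the soft phloroglucinolate carbon then attacks the unsubstituted allyl terminus outside the coordination sphere (O-allylation is reversible under Pd), so the linear E-geranyl group ends up on a prenyl-bearing ring carbon, and because the two prenyl-bearing carbons of 12 have enantiotopic faces the chiral pocket of the ligand decides which face reacts and so sets the quaternary centre as R.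

**Compound list**
1 | ethyl acetoacetate (ethyl 3-oxobutanoate) | CCOC(=O)CC(C)=O | starting material
2 | prenyl bromide (1-bromo-3-methylbut-2-ene) | CC(C)=CCBr | starting material
3 | ethyl 7-methyl-3-oxooct-6-enoate | CCOC(=O)CC(=O)CCC=C(C)C | intermediate
4 | benzoyl chloride | O=C(Cl)c1ccccc1 | starting material
5 | ethyl 2-benzoyl-7-methyl-3-oxooct-6-enoate (enolised, C2 not configurationally stable) | CCOC(=O)C(C(=O)c1ccccc1)C(=O)CCC=C(C)C | intermediate
6 | 2-methylbut-3-en-2-ol | CC(C)(O)C=C | starting material
7 | triethyl orthoacetate | CCOC(C)(OCC)OCC | starting material
8 | mixed orthoester 3-(1,1-diethoxyethoxy)-3-methylbut-1-ene (not isolated) | CCOC(C)(OCC)OC(C)(C)C=C | intermediate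
9 | ketene acetal 3-(1-ethoxyethenyloxy)-3-methylbut-1-ene (not isolated) | C=C(OCC)OC(C)(C)C=C | intermediate
10 | ethyl 5-methylhex-4-enoate | CCOC(=O)CCC=C(C)C | intermediate
11 | ethyl 2-benzoyl-9-methyl-4-(3-methylbut-2-enyl)-3,5-dioxodec-8-enoate (polyanion in the flask, epimers and enol forms, not isolated) | CCOC(=O)C(C(=O)c1ccccc1)C(=O)C(CC=C(C)C)C(=O)CCC=C(C)C | intermediate
12 | clusiaphenone B, [2,4,6-trihydroxy-3,5-bis(3-methylbut-2-enyl)phenyl](phenyl)methanone | CC(C)=CCc1c(O)c(CC=C(C)C)c(O)c(C(=O)c2ccccc2)c1O | intermediate
13 | geraniol, (2E)-3,7-dimethylocta-2,6-dien-1-ol | CC(C)=CCC/C(C)=C/CO | starting material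
14 | methyl chloroformate | COC(=O)Cl | starting material
15 | geranyl methyl carbonate, (2E)-3,7-dimethylocta-2,6-dienyl methyl carbonate | CC(C)=CCC/C(C)=C/COC(=O)OC | intermediate
16 | kolanone, (6R)-6-[(2E)-3,7-dimethylocta-2,6-dienyl]-3-hydroxy-2-[hydroxy(phenyl)methylidene]-4,6-bis(3-methylbut-2-enyl)cyclohex-3-ene-1,5-dione | CC(C)=CCC/C(C)=C/C[C@]1(CC=C(C)C)C(=O)C(CC=C(C)C)=C(O)/C(=C(\O)c2ccccc2)C1=O | target

**Totals**
Total step count: 6. Longest linear sequence: 4 steps (steps 1, 2, 4, 6).

**Steps most likely to fail**

Step 6. What may go wrong: insufficient facial discrimination of the flat phenolate in the outer-sphere attack, attack at the substituted allyl terminus (reverse-geranyl product), E/Z scrambling of the π-allyl unit, and over-alkylation. The fallback sets out from 12 and comes back at 16. It is an asymmetric phase-transfer alkylation: 12 is treated with commercial geranyl bromide F1, a cinchona-derived N-(9-anthracenylmethyl) quaternary ammonium salt (10 mol %) and CsOH·H2O in toluene/CH2Cl2 at −40 °C. The chiral ion pair directs a direct SN2 displacement in which no π-allyl complex exists, so the linear E-geranyl group is transferred without isomerisation; the pseudo-enantiomeric catalyst (cinchonine- or cinchonidine-derived) is chosen for the R product.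

Step 4. What may go wrong: quenching of the dianion by proton transfer from 10 or from the acylated intermediate, closure of the polyanion onto the benzoyl carbonyl (aldol mode) or through oxygen (lactonisation) instead of onto the ester, and retro-Claisen loss of an acyl group. The fallback sets out from 2 and comes back at 12. The ring is taken from a commercial arene instead of being built: commercial 2,4,6-trihydroxybenzophenone F2 is C-prenylated twice with 2 in aqueous KOH at 0 °C (electrophilic substitution of the phenolate at its two free ring positions), and 12 is separated from mono- and O-prenylated material by chromatography.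

Step 2. What may go wrong: O-benzoylation of the enolate, a second acylation, or deacylation of the triacylmethane during work-up. The fallback sets out from 10 and comes back at 5. The other acyl bond of the triacylmethane is made instead: 10 is saponified (LiOH, THF/H2O, then HCl) to 5-methylhex-4-enoic acid F3, this is converted into 5-methylhex-4-enoyl chloride F4 ((COCl)2, cat. DMF, CH2Cl2), and commercial ethyl benzoylacetate F5 is C-acylated with F4 (MgCl2, Et3N, MeCN, 0 °C), the nucleophile now being the less hindered benzoylacetate.

**Further compounds**
F1 | step 6 | geranyl bromide | CC(C)=CCC/C(C)=C/CBr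
F2 | step 4 | 2,4,6-trihydroxybenzophenone | O=C(c1ccccc1)c1c(O)cc(O)cc1O
F3 | step 2 | 5-methylhex-4-enoic acid | CC(C)=CCCC(=O)O
F4 | step 2 | 5-methylhex-4-enoyl chloride | CC(C)=CCCC(=O)Cl
F5 | step 2 | ethyl benzoylacetate | CCOC(=O)CC(=O)c1ccccc1
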